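**Retrosynthetic overview**

1. Numbering: the flavanone unit has rings A, C and B (atoms plain and primed), and the luteolin unit has double-primed atoms. The target is released from its octabenzyl ether by neutral hydrogenolysis.
2. Key disconnection, C3–C4 of flavanone ring C: the octabenzyl ether is an isomer of an achiral 2-(1-arylvinyloxy)benzaldehyde. An enantioselective rhodium-catalysed intramolecular hydroacylation should fold this aldehyde into ring C, the C4 ketone and the C2 stereocentre in one operation.
3. Enabling feature: in ring C the carbonyl carbon C4 sits on ring A ortho to O1, C3 is an unsubstituted CH2, and C2 is a tertiary O,aryl-substituted C–H β to the ketone. Ring C therefore maps atom for atom onto formyl C–H plus O–C(Ar)=CH2. The formyl H becomes H-2, and O1 and the 5-oxygen flank the formyl group and can hold the metal.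
4. The open precursor comes from a Suzuki–Miyaura coupling (C6'–C8'') of an 8-iodoluteolin ether with a ring-B boronate. The enol ether (O1–C2) of that boronate comes from Mitsunobu etherification of a chlorohydrin followed by dehydrochlorination.
5. Ring order: the three luteolin rings are bought intact, and rings A and B are bought as benzaldehydes. Flavanone ring C is the only ring made, last but one.

Key step: step 10

Assumption: the target SMILES fixes only C2, which is R (O1 > C1' > C3 > H). The C6'–C8'' biaryl axis carries no descriptor, so it is treated as not fixed and no axial control is attempted.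

**Step 1**
Reactants: 1 luteolin
Product: 2 5,7,3',4'-tetra-O-benzylluteolin
Conditions: BnBr (6 equiv), K2CO3 (8 equiv), DMF, 80 °C
Reagents that add atoms: benzyl bromide, BrCc1ccccc1
Why: Williamson etherification in which excess reagent and heat also alkylate the hydrogen-bonded 5-OH, which must be capped so that the next step goes to C8.

**Step 2**
Reactants: 2 5,7,3',4'-tetra-O-benzylluteolin
Product: 3 8-iodo-5,7,3',4'-tetra-O-benzylluteolin
Conditions: NIS (1.1 equiv), CF3CO2H (0.2 equiv), CH2Cl2/MeCN, 0 °C to rt, dark
Reagents that add atoms: N-iodosuccinimide, O=C1CCC(=O)N1I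
Why: Electrophilic aromatic iodination should hit the trioxygenated ring of the flavone at C8, because fully O-alkylated 5,7-dioxygenated flavones halogenate there and C6 is wedged between two benzyloxy groups.

**Step 3**
Reactants: 4 2,4,6-trihydroxybenzaldehyde
Product: 5 2,4-bis(benzyloxy)-6-hydroxybenzaldehyde
Conditions: BnBr (2.05 equiv), K2CO3 (2.1 equiv), DMF, 0 °C to rt
Reagents that add atoms: benzyl bromide, BrCc1ccccc1
Why: Williamson etherification should stop at the bis-ether because the last ortho OH is locked in a hydrogen bond to the formyl oxygen and is the least nucleophilic.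

**Step 4**
Reactants: 6 3,4-bis(benzyloxy)benzaldehyde
Product: 7 4,5-bis(benzyloxy)-2-bromobenzaldehyde
Conditions: Br2 (1.05 equiv), NaOAc, AcOH, rt
Reagents that add atoms: bromine, BrBr
Why: Electrophilic bromination of 3,4-dialkoxybenzaldehydes goes reliably para to the 3-alkoxy group, which is the future C6', and acetate buffers the HBr so the benzyl ethers survive.

**Step 5**
Reactants: 7 4,5-bis(benzyloxy)-2-bromobenzaldehyde
Product: 8 rac-1-[4,5-bis(benzyloxy)-2-bromophenyl]-2-chloroethan-1-ol
Conditions: ICH2Cl (1.5 equiv), MeLi·LiBr (1.4 equiv), THF, −78 °C; then AcOH, −78 °C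
Reagents that add atoms: chloroiodomethane, ClCI
Why: Chloromethyllithium, made in the presence of the aldehyde by fast I/Li exchange, adds 1,2 to the formyl group before methyllithium can touch the aldehyde or the aryl bromide, and the cold acidic quench stops at the chlorohydrin, whose racemic centre is of no consequence.

**Step 6**
Reactants: 8 rac-1-[4,5-bis(benzyloxy)-2-bromophenyl]-2-chloroethan-1-ol; 5 2,4-bis(benzyloxy)-6-hydroxybenzaldehyde
Product: 9 rac-2,4-bis(benzyloxy)-6-{1-[4,5-bis(benzyloxy)-2-bromophenyl]-2-chloroethoxy}benzaldehyde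
Conditions: PPh3, DIAD, THF, 0 °C to rt
Reagents that add atoms: none
Why: Mitsunobu etherification forms O1–C2, because the acidic salicylaldehyde-type phenol is a good pronucleophile for the activated benzylic alcohol, and the racemic centre is erased in step 7.

**Step 7**
Reactants: 9 rac-2,4-bis(benzyloxy)-6-{1-[4,5-bis(benzyloxy)-2-bromophenyl]-2-chloroethoxy}benzaldehyde
Product: 10 2,4-bis(benzyloxy)-6-({1-[4,5-bis(benzyloxy)-2-bromophenyl]ethenyl}oxy)benzaldehyde
Conditions: KOtBu (1.3 equiv), THF, −20 to 0 °C; Et3N-deactivated silica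
Reagents that add atoms: none
Why: E2 dehydrochlorination of a β-chloro ether is the classical route to aryl vinyl ethers, and here the C–H removed is benzylic and α to oxygen while chloride is by far the better leaving group, so the 1,1-disubstituted enol ether should form.

**Step 8**
Reactants: 10 2,4-bis(benzyloxy)-6-({1-[4,5-bis(benzyloxy)-2-bromophenyl]ethenyl}oxy)benzaldehyde
Product: 11 2,4-bis(benzyloxy)-6-({1-[4,5-bis(benzyloxy)-2-(4,4,5,5-tetramethyl-1,3,2-dioxaborolan-2-yl)phenyl]ethenyl}oxy)benzaldehyde
Conditions: B2pin2, KOAc, PdCl2(dppf) (5 mol %), 1,4-dioxane, 85 °C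
Reagents that add atoms: bis(pinacolato)diboron, CC1(C)OB(OC1(C)C)B1OC(C)(C)C(C)(C)O1
Why: In the Miyaura borylation, zerovalent palladium inserts into the C6'–Br bond and acetate-assisted transmetalation delivers the boronate under conditions too mild to disturb the aldehyde or enol ether or to allow C–H arylation of ring A.

**Step 9**
Reactants: 11 ring-B pinacol boronate; 3 8-iodo-5,7,3',4'-tetra-O-benzylluteolin
Product: 12 2,4-bis(benzyloxy)-6-({1-[4,5-bis(benzyloxy)-2-(5,7,3',4'-tetra-O-benzylluteolin-8-yl)phenyl]ethenyl}oxy)benzaldehyde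
Conditions: Pd(OAc)2 (5 mol %), SPhos (10 mol %), K3PO4, toluene/H2O, 70 °C
Reagents that add atoms: none
Why: In the Suzuki–Miyaura coupling the bulky electron-rich biarylphosphine supports insertion into the hindered C8''–I bond and formation of a triply ortho-substituted biaryl, and placing boron on ring B avoids a 2,6-dioxygenated arylboron reagent that would protodeborylate.

**Step 10**
Reactants: 12 aldehyde/enol ether biaryl
Product: 13 (2R)-5,7,3',4'-tetra-O-benzyl-6'-(5,7,3',4'-tetra-O-benzylluteolin-8-yl)eriodictyol
Conditions: [Rh(cod)Cl]2 (5 mol %), (R)-DTBM-SEGPHOS (11 mol %), NaB[3,5-(CF3)2C6H3]4 (10 mol %), 4 Å MS, 1,2-dichloroethane, 60 °C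
Reagents that add atoms: none
Why: Proposed new method: the cationic monovalent rhodium bisphosphine should add oxidatively into the formyl C–H bond, the enol ether C=C should then insert into Rh–H with hydride going to the O,aryl-bearing C2 and rhodium to the terminal CH2, and C–C reductive elimination from the seven-membered acyl–alkyl rhodacycle should forge C3–C4 and free the catalyst. The closest known reaction type is the enantioselective rhodium-catalysed intramolecular hydroacylation of 1,1-disubstituted alkenes (2-(1-arylvinyl)benzaldehydes to 3-arylindanones, ortho-(2-substituted allyl)benzaldehydes to 3-substituted tetralones, N-(1-substituted vinyl)indole-2-carbaldehydes to β-substituted cyclic ketones), whereas closure of an aryl 1-arylvinyl ether to a flavanone has not been shown. Ring C closes in a formal 6-endo-trig mode, with both alkene carbons ending up in the ring. C2 is set by the axially chiral bisphosphine alone, which must steer hydride to the Si face of C2 to give R; the hand of the ligand is to be confirmed on bromide 10 as a model, and both hands are available. The step needs 6-endo over 5-exo closure, hydroacylation over decarbonylation, and one alkene face: geminal disubstitution forces the 5-exo path through a tertiary alkylrhodium, the oxygen-polarised alkene (C2 positive, C3 negative) matches hydride to C2, the alkene has no allylic hydrogen and cannot isomerise, and O1 and the 5-benzyloxy oxygen beside the acyl carbon should stabilise the acylrhodium hydride against CO loss. Because the reaction is a neutral isomerisation placed after all basic steps, the base-labile C2 centre is not exposed to ring opening.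

**Step 11**
Reactants: 13 (2R)-octabenzyl ether
Product: 14 target, (2R)-6'-(luteolin-8-yl)eriodictyol (CNP0228504.1)
Conditions: H2 (1 atm), 10% Pd/C, THF/MeOH, rt; reversed-phase purification with 0.1% HCO2H
Reagents that add atoms: none
Why: Neutral hydrogenolysis of aryl benzyl ethers is much faster at 1 atm than reduction of the flavone C2''=C3'' bond or cleavage of the cyclic C2–O1 bond, and without base the C2 centre cannot racemise through the ring-opened chalcone.

**Compound list**

1 | luteolin | O=c1cc(-c2ccc(O)c(O)c2)oc2cc(O)cc(O)c12 | starting material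
2 | 5,7,3',4'-tetra-O-benzylluteolin | O=c1cc(-c2ccc(OCc3ccccc3)c(OCc3ccccc3)c2)oc2cc(OCc3ccccc3)cc(OCc3ccccc3)c12 | intermediate
3 | 8-iodo-5,7,3',4'-tetra-O-benzylluteolin | Ic1c(OCc2ccccc2)cc(OCc2ccccc2)c2c(=O)cc(-c3ccc(OCc4ccccc4)c(OCc4ccccc4)c3)oc12 | intermediate
4 | 2,4,6-trihydroxybenzaldehyde | O=Cc1c(O)cc(O)cc1O | starting material
5 | 2,4-bis(benzyloxy)-6-hydroxybenzaldehyde | O=Cc1c(O)cc(OCc2ccccc2)cc1OCc1ccccc1 | intermediate
6 | 3,4-bis(benzyloxy)benzaldehyde | O=Cc1ccc(OCc2ccccc2)c(OCc2ccccc2)c1 | starting material
7 | 4,5-bis(benzyloxy)-2-bromobenzaldehyde | O=Cc1cc(OCc2ccccc2)c(OCc2ccccc2)cc1Br | intermediate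
8 | rac-1-[4,5-bis(benzyloxy)-2-bromophenyl]-2-chloroethan-1-ol | OC(CCl)c1cc(OCc2ccccc2)c(OCc2ccccc2)cc1Br | intermediate
9 | rac-2,4-bis(benzyloxy)-6-{1-[4,5-bis(benzyloxy)-2-bromophenyl]-2-chloroethoxy}benzaldehyde | O=Cc1c(OC(CCl)c2cc(OCc3ccccc3)c(OCc3ccccc3)cc2Br)cc(OCc2ccccc2)cc1OCc1ccccc1 | intermediate
10 | 2,4-bis(benzyloxy)-6-({1-[4,5-bis(benzyloxy)-2-bromophenyl]ethenyl}oxy)benzaldehyde | O=Cc1c(OC(=C)c2cc(OCc3ccccc3)c(OCc3ccccc3)cc2Br)cc(OCc2ccccc2)cc1OCc1ccccc1 | intermediate
11 | ring-B pinacol boronate of 10 | O=Cc1c(OC(=C)c2cc(OCc3ccccc3)c(OCc3ccccc3)cc2B2OC(C)(C)C(C)(C)O2)cc(OCc2ccccc2)cc1OCc1ccccc1 | intermediate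
12 | aldehyde/enol ether biaryl (open isomer of 13) | O=Cc1c(OC(=C)c2cc(OCc3ccccc3)c(OCc3ccccc3)cc2-c2c(OCc3ccccc3)cc(OCc3ccccc3)c3c(=O)cc(-c4ccc(OCc5ccccc5)c(OCc5ccccc5)c4)oc23)cc(OCc2ccccc2)cc1OCc1ccccc1 | intermediate
13 | (2R)-octa-O-benzyl ether of the target | O=C1C[C@H](c2cc(OCc3ccccc3)c(OCc3ccccc3)cc2-c2c(OCc3ccccc3)cc(OCc3ccccc3)c3c(=O)cc(-c4ccc(OCc5ccccc5)c(OCc5ccccc5)c4)oc23)Oc2cc(OCc3ccccc3)cc(OCc3ccccc3)c21 | intermediate
14 | (2R)-6'-(luteolin-8-yl)eriodictyol, CNP0228504.1 | O=C1C[C@H](c2cc(O)c(O)cc2-c2c(O)cc(O)c3c(=O)cc(-c4ccc(O)c(O)c4)oc23)Oc2cc(O)cc(O)c21 | target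

**Step count**

Total step count: 11.
Longest linear sequence: 8 steps (steps 4 to 11, from 6).

**Steps most likely to fail**

**Step 10 (the proposed new method).**
- Risks: insertion at the crowded enol ether may be slow, the acylrhodium hydride may lose CO, or facial selectivity may be poor.
- The fallback sets out from 9 and keeps the chloride instead of eliminating it.
- Miyaura borylation of 9 (B2pin2, KOAc, PdCl2(dppf), dioxane) should give the chloro boronate F1.
- Suzuki–Miyaura coupling of this with 3, under the conditions of step 9, should give the chloro aldehyde biaryl F2.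
- A thiazolium-derived N-heterocyclic carbene (3-benzyl-5-(2-hydroxyethyl)-4-methylthiazolium chloride, 20 mol %, DBU, THF, reflux) then turns the aldehyde into its acyl anion equivalent. This displaces the primary chloride in a 6-exo-tet closure of the same C3–C4 bond. The reaction is known for making chroman-4-ones from 2-(2-haloethoxy)benzaldehydes, and it should give the racemic octabenzyl flavanone F3.
- Preparative HPLC on a chiral stationary phase separates 13, where the route is rejoined, from the (2S)-octabenzyl flavanone F4. The latter can be re-racemised with DBU through the ring-opened chalcone and recycled.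

**Step 9.**
- Risks: transmetalation to a doubly ortho-flanked arylpalladium may be sluggish, and the electron-rich boronate may protodeborylate.
- The fallback sets out from 3, reverses the polarity and skips the boronate.
- Direct insertion of LiCl-activated zinc dust (THF, 50 °C) into the C8''–I bond should give the flavon-8-ylzinc iodide F5, which tolerates the flavone carbonyl and aldehydes.
- Negishi coupling of this with bromide 10 (Pd(OAc)2, SPhos, THF, 50 °C) comes back to the route at 12.

**Step 7.**
- Risks: elimination may run in the other direction with loss of the stabilised aryloxide, or the strong base may attack the aldehyde.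
- The fallback sets out from 9 and replaces the base-induced E2 by a thermal syn elimination.
- Displacement of chloride with benzeneselenol (K2CO3, DMF, rt) should give the phenyl selenide F6.
- Oxidation with mCPBA (1 equiv, CH2Cl2, −78 °C) should give the selenoxide F7.
- Warming with iPr2NH lets the selenoxide eliminate across the only available β C–H, the benzylic one, and the route is rejoined at 10.

**Further compounds**

F1 | step 10 | rac-chloro boronate (9 with Bpin in place of Br) | O=Cc1c(OC(CCl)c2cc(OCc3ccccc3)c(OCc3ccccc3)cc2B2OC(C)(C)C(C)(C)O2)cc(OCc2ccccc2)cc1OCc1ccccc1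
F2 | step 10 | rac-chloro aldehyde biaryl | O=Cc1c(OC(CCl)c2cc(OCc3ccccc3)c(OCc3ccccc3)cc2-c2c(OCc3ccccc3)cc(OCc3ccccc3)c3c(=O)cc(-c4ccc(OCc5ccccc5)c(OCc5ccccc5)c4)oc23)cc(OCc2ccccc2)cc1OCc1ccccc1
F3 | step 10 | racemic octabenzyl flavanone | O=C1CC(c2cc(OCc3ccccc3)c(OCc3ccccc3)cc2-c2c(OCc3ccccc3)cc(OCc3ccccc3)c3c(=O)cc(-c4ccc(OCc5ccccc5)c(OCc5ccccc5)c4)oc23)Oc2cc(OCc3ccccc3)cc(OCc3ccccc3)c21
F4 | step 10 | (2S)-octabenzyl flavanone | O=C1C[C@@H](c2cc(OCc3ccccc3)c(OCc3ccccc3)cc2-c2c(OCc3ccccc3)cc(OCc3ccccc3)c3c(=O)cc(-c4ccc(OCc5ccccc5)c(OCc5ccccc5)c4)oc23)Oc2cc(OCc3ccccc3)cc(OCc3ccccc3)c21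
F5 | step 9 | (5,7,3',4'-tetra-O-benzylluteolin-8-yl)zinc iodide | I[Zn]c1c(OCc2ccccc2)cc(OCc2ccccc2)c2c(=O)cc(-c3ccc(OCc4ccccc4)c(OCc4ccccc4)c3)oc12
F6 | step 7 | rac-phenyl selenide (9 with SePh in place of Cl) | O=Cc1c(OC(C[Se]c2ccccc2)c2cc(OCc3ccccc3)c(OCc3ccccc3)cc2Br)cc(OCc2ccccc2)cc1OCc1ccccc1
F7 | step 7 | selenoxide of F6 | O=Cc1c(OC(C[Se](=O)c2ccccc2)c2cc(OCc3ccccc3)c(OCc3ccccc3)cc2Br)cc(OCc2ccccc2)cc1OCc1ccccc1
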